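**Plan**

- Numbering: ring A C1 (OMe), C2 (side chain), C5 (aryl ether), C6 (CO2H); ring B C1′ (ether O), C2′ (OH), C4′ (CH3), C6′ (CH2OH).
- Retrosynthesis: first the three silicon-based protecting groups are removed, then the C5–O(C1′) ether bond and the C6–CO2H bond are cut together.
- Enabling feature: C1-OMe, C6-CO2H and C5-OAr sit on three neighbouring ring A carbons. This is the pattern left when a nucleophile and an electrophile add across the C5–C6 triple bond of a 3-methoxybenzyne.
- Forward: the ring A o-silylaryl triflate is made from resorcinol (7 steps) and the ring B phenol from creosol (5 steps). They are joined with CO2 in one operation and deprotected once; no ring is formed, the two arenes are linked through oxygen.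
- Stereochemistry: the single (S) carbinol centre comes from asymmetric transfer hydrogenation of the aryl isobutyl ketone with the (S,S)-TsDPEN ruthenium catalyst and is carried on as a TBS ether.

Key step: step 13

**Route**

Step 1
Reactants: 1 resorcinol; 2 isovaleryl chloride
Product: 3 1-(2,4-dihydroxyphenyl)-3-methylbutan-1-one
Conditions: AlCl3 (2.5 equiv), PhNO2, 0 °C to 50 °C; aq. HCl
Reagents that add atoms: none
Why: Friedel–Crafts acylation (with Fries equilibration of any O-acyl material) places the acyl group at C4 of resorcinol, para to one hydroxyl and ortho to the other, and the first acyl group deactivates the ring towards a second acylation.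

Step 2
Reactants: 3 1-(2,4-dihydroxyphenyl)-3-methylbutan-1-one
Product: 4 3-hydroxy-4-(3-methylbutanoyl)phenyl N-isopropylcarbamate
Conditions: i-PrNCO (1.05 equiv), Et3N (0.2 equiv), CH2Cl2, 0 °C to rt
Reagents that add atoms: isopropyl isocyanate CC(C)N=C=O
Why: Base-catalysed carbamoylation of a phenol by an isocyanate should occur at the free, more acidic 4-OH, because the 2-OH is hydrogen-bonded to the ketone and hindered.

Step 3
Reactants: 4 3-hydroxy-4-(3-methylbutanoyl)phenyl N-isopropylcarbamate
Product: 5 3-methoxy-4-(3-methylbutanoyl)phenyl N-isopropylcarbamate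
Conditions: MeOH, PPh3, DIAD, THF, 0 °C to rt
Reagents that add atoms: methanol CO
Why: Mitsunobu etherification methylates the chelated phenol without a carbonate base, which could cleave the para-acyl-activated N–H carbamate by E1cB loss of isopropyl isocyanate; the carbamate N–H is too weakly acidic to be alkylated.

Step 4
Reactants: 5 3-methoxy-4-(3-methylbutanoyl)phenyl N-isopropylcarbamate
Product: 6 4-[(1S)-1-hydroxy-3-methylbutyl]-3-methoxyphenyl N-isopropylcarbamate
Conditions: RuCl[(S,S)-TsDPEN](p-cymene) (1 mol %), HCO2H/Et3N (5:2), EtOAc, 40 °C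
Reagents that add atoms: none
Why: Noyori asymmetric transfer hydrogenation of an aryl alkyl ketone; the (S,S)-TsDPEN ruthenium hydride places the substrate arene against its p-cymene ligand (CH/π contact) and should deliver hydride to the face that gives the (S) alcohol, as in the acetophenone to (S)-1-phenylethanol case.

Step 5
Reactants: 6 4-[(1S)-1-hydroxy-3-methylbutyl]-3-methoxyphenyl N-isopropylcarbamate
Product: 7 4-[(1S)-1-(tert-butyldimethylsilyloxy)-3-methylbutyl]-3-methoxyphenyl N-isopropylcarbamate
Conditions: TBSCl, imidazole, DMF, rt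
Reagents that add atoms: tert-butyldimethylsilyl chloride CC(C)(C)[Si](C)(C)Cl
Why: Imidazole-promoted O-silylation of the secondary benzylic alcohol; the carbamate N–H does not react under these conditions and the C–O bond of the stereocentre is not touched.

Step 6
Reactants: 7 4-[(1S)-1-(tert-butyldimethylsilyloxy)-3-methylbutyl]-3-methoxyphenyl N-isopropylcarbamate
Product: 11 4-[(1S)-1-(tert-butyldimethylsilyloxy)-3-methylbutyl]-3-methoxy-2-(trimethylsilyl)phenyl N-isopropylcarbamate, via N-silyl carbamate 8 (not isolated), via aryllithium 9 (not isolated), via N-silyl C-silyl carbamate 10 (not isolated)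
Conditions: TBSOTf, TMEDA, Et2O, 0 °C to rt; n-BuLi, TMEDA, −78 °C; TMSCl, −78 °C to rt; aq. NH4Cl then brief cold aq. NaHSO4 wash
Reagents that add atoms: chlorotrimethylsilane C[Si](C)(C)Cl; tert-butyldimethylsilyl triflate CC(C)(C)[Si](C)(C)OS(=O)(=O)C(F)(F)F (its silyl group stays only in 8 to 10 and is lost on work-up)
Why: Directed ortho-metalation: transient N-silylation makes the carbamate a strong directing group, n-BuLi/TMEDA removes the ring proton at C6 (flanked by the methoxy and carbamate oxygens), the aryllithium is silylated at −78 °C before an anionic ortho-Fries shift can occur, and the N–Si bond hydrolyses on work-up.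

Step 7
Reactants: 11 4-[(1S)-1-(tert-butyldimethylsilyloxy)-3-methylbutyl]-3-methoxy-2-(trimethylsilyl)phenyl N-isopropylcarbamate
Product: 13 4-[(1S)-1-(tert-butyldimethylsilyloxy)-3-methylbutyl]-3-methoxy-2-(trimethylsilyl)phenyl trifluoromethanesulfonate, via phenol 12 (not isolated)
Conditions: DBU, Et2NH, MeCN, 40 °C; then PhNTf2, rt
Reagents that add atoms: N-phenylbis(trifluoromethanesulfonimide) O=S(=O)(N(c1ccccc1)S(=O)(=O)C(F)(F)F)C(F)(F)F
Why: DBU-induced E1cB cleavage of the N-monosubstituted aryl carbamate (the isocyanate is trapped by Et2NH as a urea) frees the hindered phenoxide, which is triflated in the same flask; the conditions are mild enough to keep the aryl–silicon bond and the TBS ether.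

Step 8
Reactants: 14 creosol (2-methoxy-4-methylphenol)
Product: 15 2-hydroxy-3-methoxy-5-methylbenzaldehyde
Conditions: MgCl2, Et3N, (CH2O)n, THF, reflux; aq. HCl
Reagents that add atoms: paraformaldehyde, as formaldehyde C=O
Why: Magnesium-mediated ortho-formylation (Casnati–Skattebøl): the magnesium phenoxide directs formaldehyde to the only free ortho position, the para position being blocked by methyl, and a second formaldehyde oxidises the hydroxymethyl intermediate to the aldehyde.

Step 9
Reactants: 15 2-hydroxy-3-methoxy-5-methylbenzaldehyde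
Product: 16 2,3-dihydroxy-5-methylbenzaldehyde
Conditions: BBr3, CH2Cl2, −78 °C to 0 °C; H2O
Reagents that add atoms: none
Why: Lewis-acid demethylation of the aryl methyl ether by BBr3, which the salicylaldehyde carbonyl tolerates, as in the conversion of o-vanillin into 2,3-dihydroxybenzaldehyde.

Step 10
Reactants: 16 2,3-dihydroxy-5-methylbenzaldehyde
Product: 18 2-hydroxy-5-methyl-3-{[2-(trimethylsilyl)ethoxy]methoxy}benzaldehyde, via disodium catecholate 17 (not isolated)
Conditions: NaH (2.2 equiv), THF/DMF, 0 °C; SEMCl (1.0 equiv), 0 °C to rt; aq. NH4Cl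
Reagents that add atoms: 2-(trimethylsilyl)ethoxymethyl chloride C[Si](C)(C)CCOCCl
Why: Williamson-type mono-O-alkylation of a catecholate dianion: the 2-oxide is conjugated with and chelated to the formyl group and therefore the weaker nucleophile, so one equivalent of SEMCl should react at the more basic 3-oxide.

Step 11
Reactants: 18 2-hydroxy-5-methyl-3-{[2-(trimethylsilyl)ethoxy]methoxy}benzaldehyde
Product: 19 2-(hydroxymethyl)-4-methyl-6-{[2-(trimethylsilyl)ethoxy]methoxy}phenol
Conditions: NaBH4, MeOH, 0 °C
Reagents that add atoms: none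
Why: Borohydride reduction of the aldehyde to the benzylic alcohol; the SEM acetal is inert to hydride and the neutral work-up avoids quinone methide formation.

Step 12
Reactants: 19 2-(hydroxymethyl)-4-methyl-6-{[2-(trimethylsilyl)ethoxy]methoxy}phenol
Product: 20 2-{[(tert-butyldimethylsilyl)oxy]methyl}-4-methyl-6-{[2-(trimethylsilyl)ethoxy]methoxy}phenol
Conditions: TBSCl (1.05 equiv), imidazole, CH2Cl2, 0 °C
Reagents that add atoms: tert-butyldimethylsilyl chloride CC(C)(C)[Si](C)(C)Cl
Why: Chemoselective silylation: the primary benzylic alcohol reacts faster with one equivalent of TBSCl than the phenol, which is flanked by two ortho substituents.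

Step 13
Reactants: 13 4-[(1S)-1-(tert-butyldimethylsilyloxy)-3-methylbutyl]-3-methoxy-2-(trimethylsilyl)phenyl trifluoromethanesulfonate; 20 2-{[(tert-butyldimethylsilyl)oxy]methyl}-4-methyl-6-{[2-(trimethylsilyl)ethoxy]methoxy}phenol; 21 carbon dioxide
Product: 24 6-(2-{[(tert-butyldimethylsilyl)oxy]methyl}-4-methyl-6-{[2-(trimethylsilyl)ethoxy]methoxy}phenoxy)-3-[(1S)-1-(tert-butyldimethylsilyloxy)-3-methylbutyl]-2-methoxybenzoic acid, via potassium phenoxide 22 (not isolated), via aryne 23 (not isolated)
Conditions: 20, KH, THF, 0 °C; then CO2 (1 atm), KF, 18-crown-6, slow addition of 13, THF, 0 °C to rt; cold dilute aq. HCl to pH 4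
Reagents that add atoms: none
Why: Proposed new method: fluoride attacks the C6 trimethylsilyl group of 13 and triflate leaves from C5 to give the C5–C6 aryne 23, the potassium phenoxide 22 adds through oxygen at C5, and the aryl anion that develops at C6 is captured by dissolved CO2, so the C5–O and C6–CO2H bonds form in one operation. The closest known reaction types are the three-component coupling of arynes, amines and CO2 to anthranilic acids under KF/18-crown-6 in THF and the fluoride-mediated O-arylation of phenols by o-silylaryl triflates; the new element is a phenoxide as the nucleophile of the CO2 coupling. No ring is closed and no stereocentre is formed; the (S) silyl ether is a spectator. The step needs regioselectivity for oxygen at C5 and not C6: the C1 methoxy group distorts the aryne so that C5 is the more linear and more electrophilic terminus, the negative charge builds up at C6 next to the inductively withdrawing C–O bond, and the methoxy group also shields C6. It needs carboxylation to beat protonation: the phenol is fully deprotonated beforehand with KH so that hydrogen is the only by-product, THF offers no acidic C–H, CO2 is in excess, and both ortho positions and the para position of ring B are substituted so that neither C-arylation nor anion transfer to a ring B ortho position can compete. Carbonate formation at the di-ortho-substituted phenoxide oxygen should be weak and reversible, and slow addition of 13 keeps the aryne and triflate concentrations low.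

Step 14
Reactants: 24 6-(2-{[(tert-butyldimethylsilyl)oxy]methyl}-4-methyl-6-{[2-(trimethylsilyl)ethoxy]methoxy}phenoxy)-3-[(1S)-1-(tert-butyldimethylsilyloxy)-3-methylbutyl]-2-methoxybenzoic acid
Product: 25 6-[2-hydroxy-6-(hydroxymethyl)-4-methylphenoxy]-3-[(1S)-1-hydroxy-3-methylbutyl]-2-methoxybenzoic acid (CNP0221397.1)
Conditions: Bu4NF (8 equiv), ethylenediamine, THF, rt to 60 °C; aq. NH4Cl then citric acid to pH 5, 0 °C
Reagents that add atoms: none
Why: Fluoride-mediated desilylation cleaves both TBS ethers and, on warming, attacks the SEM silicon with fragmentation to fluorotrimethylsilane, ethene, formaldehyde (trapped by ethylenediamine) and the phenoxide; no bond at the stereocentre is broken and the cold, weakly acidic work-up avoids ionisation of the electron-rich benzylic alcohol.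

**Compound list**

1 | resorcinol | Oc1cccc(O)c1 | starting material
2 | isovaleryl chloride | CC(C)CC(=O)Cl | starting material
3 | 1-(2,4-dihydroxyphenyl)-3-methylbutan-1-one | CC(C)CC(=O)c1ccc(O)cc1O | intermediate
4 | 3-hydroxy-4-(3-methylbutanoyl)phenyl N-isopropylcarbamate | CC(C)CC(=O)c1ccc(OC(=O)NC(C)C)cc1O | intermediate
5 | 3-methoxy-4-(3-methylbutanoyl)phenyl N-isopropylcarbamate | COc1cc(OC(=O)NC(C)C)ccc1C(=O)CC(C)C | intermediate
6 | 4-[(1S)-1-hydroxy-3-methylbutyl]-3-methoxyphenyl N-isopropylcarbamate | COc1cc(OC(=O)NC(C)C)ccc1[C@@H](O)CC(C)C | intermediate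
7 | 4-[(1S)-1-(tert-butyldimethylsilyloxy)-3-methylbutyl]-3-methoxyphenyl N-isopropylcarbamate | COc1cc(OC(=O)NC(C)C)ccc1[C@@H](O[Si](C)(C)C(C)(C)C)CC(C)C | intermediate
8 | N-(tert-butyldimethylsilyl) derivative of 7 (N-silyl carbamate) | COc1cc(OC(=O)N(C(C)C)[Si](C)(C)C(C)(C)C)ccc1[C@@H](O[Si](C)(C)C(C)(C)C)CC(C)C | intermediate (not isolated)
9 | 2-lithio derivative of 8 (lithium between the methoxy and carbamate oxygens) | COc1c([Li])c(OC(=O)N(C(C)C)[Si](C)(C)C(C)(C)C)ccc1[C@@H](O[Si](C)(C)C(C)(C)C)CC(C)C | intermediate (not isolated)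
10 | 2-(trimethylsilyl) derivative of 8 (N-silyl C-silyl carbamate) | COc1c([Si](C)(C)C)c(OC(=O)N(C(C)C)[Si](C)(C)C(C)(C)C)ccc1[C@@H](O[Si](C)(C)C(C)(C)C)CC(C)C | intermediate (not isolated)
11 | 4-[(1S)-1-(tert-butyldimethylsilyloxy)-3-methylbutyl]-3-methoxy-2-(trimethylsilyl)phenyl N-isopropylcarbamate | COc1c([Si](C)(C)C)c(OC(=O)NC(C)C)ccc1[C@@H](O[Si](C)(C)C(C)(C)C)CC(C)C | intermediate
12 | 4-[(1S)-1-(tert-butyldimethylsilyloxy)-3-methylbutyl]-3-methoxy-2-(trimethylsilyl)phenol (present as its DBU salt) | COc1c([Si](C)(C)C)c(O)ccc1[C@@H](O[Si](C)(C)C(C)(C)C)CC(C)C | intermediate (not isolated)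
13 | 4-[(1S)-1-(tert-butyldimethylsilyloxy)-3-methylbutyl]-3-methoxy-2-(trimethylsilyl)phenyl trifluoromethanesulfonate | COc1c([Si](C)(C)C)c(OS(=O)(=O)C(F)(F)F)ccc1[C@@H](O[Si](C)(C)C(C)(C)C)CC(C)C | intermediate
14 | creosol (2-methoxy-4-methylphenol) | COc1cc(C)ccc1O | starting material
15 | 2-hydroxy-3-methoxy-5-methylbenzaldehyde | COc1cc(C)cc(C=O)c1O | intermediate
16 | 2,3-dihydroxy-5-methylbenzaldehyde | Cc1cc(O)c(O)c(C=O)c1 | intermediate
17 | disodium 3-formyl-5-methylbenzene-1,2-diolate | Cc1cc([O-])c([O-])c(C=O)c1.[Na+].[Na+] | intermediate (not isolated)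
18 | 2-hydroxy-5-methyl-3-{[2-(trimethylsilyl)ethoxy]methoxy}benzaldehyde | Cc1cc(OCOCC[Si](C)(C)C)c(O)c(C=O)c1 | intermediate
19 | 2-(hydroxymethyl)-4-methyl-6-{[2-(trimethylsilyl)ethoxy]methoxy}phenol | Cc1cc(CO)c(O)c(OCOCC[Si](C)(C)C)c1 | intermediate
20 | 2-{[(tert-butyldimethylsilyl)oxy]methyl}-4-methyl-6-{[2-(trimethylsilyl)ethoxy]methoxy}phenol | C[Si](C)(C)CCOCOc1cc(C)cc(CO[Si](C)(C)C(C)(C)C)c1O | intermediate
21 | carbon dioxide | O=C=O | starting material
22 | potassium phenoxide of 20 | C[Si](C)(C)CCOCOc1cc(C)cc(CO[Si](C)(C)C(C)(C)C)c1[O-].[K+] | intermediate (not isolated)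
23 | 4-[(1S)-1-(tert-butyldimethylsilyloxy)-3-methylbutyl]-3-methoxybenzyne (C5–C6 aryne of ring A) | COC1=C([C@@H](O[Si](C)(C)C(C)(C)C)CC(C)C)C=CC#C1 | intermediate (not isolated)
24 | 6-(2-{[(tert-butyldimethylsilyl)oxy]methyl}-4-methyl-6-{[2-(trimethylsilyl)ethoxy]methoxy}phenoxy)-3-[(1S)-1-(tert-butyldimethylsilyloxy)-3-methylbutyl]-2-methoxybenzoic acid | COc1c([C@@H](O[Si](C)(C)C(C)(C)C)CC(C)C)ccc(Oc2c(OCOCC[Si](C)(C)C)cc(C)cc2CO[Si](C)(C)C(C)(C)C)c1C(=O)O | intermediate
25 | 6-[2-hydroxy-6-(hydroxymethyl)-4-methylphenoxy]-3-[(1S)-1-hydroxy-3-methylbutyl]-2-methoxybenzoic acid | COc1c([C@@H](O)CC(C)C)ccc(Oc2c(O)cc(C)cc2CO)c1C(=O)O | target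

**Step count and risks**

Total steps: 14. Longest linear sequence: 9 (steps 1 to 7, then 13 and 14); the ring B branch is 5 steps (8 to 12) before the union.

Steps most likely to fail:

Step 13. The C6 aryl anion may be protonated before it meets CO2. The phenoxide may also enter as its carbonate and end, after acyl shift, as an isomeric aryl salicylate. The fallback uses known chemistry in two operations and sets out from 13 and 20. The aryne is generated with CsF in MeCN at rt without CO2; O-arylation of the phenol with protonation at C6 should give the C6-H diaryl ether F1. Directed ortho-lithiation with n-BuLi/TMEDA in THF at −78 °C to −20 °C, at the C6 position flanked by the methoxy and aryloxy oxygens, should give the C6 aryllithium F2. Quenching with CO2 and acidifying to pH 4 returns to the route at 24.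

Step 14. Cleavage of the aryl SEM ether by fluoride may be incomplete at temperatures the product tolerates. Released formaldehyde may hydroxymethylate ring B, and the electron-rich benzylic alcohol may ionise on work-up. The fallback sets out from 24. MgBr2·OEt2 in Et2O/MeNO2 at rt, a chelation-assisted Lewis-acid cleavage of the SEM acetal that leaves TBS ethers alone, should give the bis-TBS phenol acid F3. Bu4NF in THF at 0 °C to rt then removes the two TBS ethers under much milder conditions and returns to the route at 25.

Step 10. Regiocontrol in the mono-alkylation of the catecholate may be lost, through alkylation at the 2-oxide or double alkylation. The fallback sets out from 16 and removes the need to tell the two phenols apart. NaBH4 in MeOH should give the triol 3-(hydroxymethyl)-5-methylbenzene-1,2-diol F4. 2,2-Dimethoxypropane with PPTS in acetone ties the benzylic oxygen and the neighbouring phenol into the six-membered acetonide 2,2,6-trimethyl-4H-1,3-benzodioxin-8-ol F5, leaving only the future C2′ hydroxyl free. SEMCl with i-Pr2NEt in CH2Cl2 gives the SEM ether of the acetonide F6. Aqueous AcOH in THF at rt opens the acetonide and returns to the route at 19.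

**Further compounds**

F1 | step 13 | C6-H diaryl ether (24 without the carboxyl group) | COc1c([C@@H](O[Si](C)(C)C(C)(C)C)CC(C)C)ccc(Oc2c(OCOCC[Si](C)(C)C)cc(C)cc2CO[Si](C)(C)C(C)(C)C)c1
F2 | step 13 | C6 aryllithium of F1 | COc1c([C@@H](O[Si](C)(C)C(C)(C)C)CC(C)C)ccc(Oc2c(OCOCC[Si](C)(C)C)cc(C)cc2CO[Si](C)(C)C(C)(C)C)c1[Li]
F3 | step 14 | bis-TBS phenol acid (24 without the SEM group) | COc1c([C@@H](O[Si](C)(C)C(C)(C)C)CC(C)C)ccc(Oc2c(O)cc(C)cc2CO[Si](C)(C)C(C)(C)C)c1C(=O)O
F4 | step 10 | 3-(hydroxymethyl)-5-methylbenzene-1,2-diol | Cc1cc(O)c(O)c(CO)c1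
F5 | step 10 | 2,2,6-trimethyl-4H-1,3-benzodioxin-8-ol | Cc1cc(O)c2OC(C)(C)OCc2c1
F6 | step 10 | 2,2,6-trimethyl-8-{[2-(trimethylsilyl)ethoxy]methoxy}-4H-1,3-benzodioxine | Cc1cc(OCOCC[Si](C)(C)C)c2OC(C)(C)OCc2c1
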